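Numbering used throughout: upper unit O1, C2, C3, C4, C4a to C8a, with aromatic ring A, pyran ring C, ring B on C2 and galloyl ring G on O3; the catechin unit is primed, with aromatic ring D, pyran ring F and ring E on C2'. The units are joined C4–C8'.

## The problem

The target 20 is 3-O-galloylepigallocatechin-(4β→8)-catechin, in which two flavan units are joined by a single bond between the doubly benzylic sp3 carbon C4 and C8' of ring D, one of the two free positions (C6' and C8') of the lower phloroglucinol ring. A synthesis has to make this bond without the 4→6 isomer and without oligomers, the standing weakness of cationic couplings of two flavan units. Of the five stereocentres, C2' (R) and C3' (S) come with (+)-catechin 1 but are too remote to direct the upper unit, so C4 (R) and C3 (R) need reagent control, while C2 (R) can be derived from C3 by 1,2-induction. The upper unit is 2,3-cis and 3,4-trans, an arrangement that cannot be reached by equilibration. Thirteen hydroxyl groups must be masked, and because the free polyphenol tolerates neither acid (the C4–C8' bond ionises towards a cation stabilised by ring A) nor base and air (oxidation, gallate migration, epimerisation at C2), all masks must leave in one neutral hydrogenolysis. The enabling feature is that C2, C3 and C4 form a three-carbon chain at the aldehyde oxidation level, in which C4 carries ring D and is bonded to C4a (the ortho carbon of a phenol), C3 carries the gallate oxygen and C2 carries O1 of the same phenol. C4 and C3 are thus the β and α carbons of a ring D enal whose carbonyl carbon is C2.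

## Retrosynthesis

**20 from 19.** The thirteen O–benzyl bonds are cut last. Benzyl is the only mask that leaves under neutral conditions which spare the gallate and the C4–C8' bond. Compound 19 has the full skeleton, and the forward step only has to leave the benzylic C2–O1 and C2'–O1' ring bonds intact.

**19 from 18.** The O1–C2 bond of ring C is cut. Cutting C2–ring B at the flavan stage would mean arylating an oxocarbenium ion next to a participating gallate, which delivers ring B trans to O3, the wrong relation. Cutting C8a–O1 would need a halogen on ring A in place of the phenol that the key step requires. Diol monoester 18 is open-chain, with a free ring A phenol and a (2S) benzylic carbinol. The forward closure must go with clean inversion to give the 2,3-cis flavan.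

**18 from 16 and 13 (through 17).** The C2–ring B bond is cut to the aldehyde form of lactol 16 and the aryl Grignard reagent 17 made from bromide 13. Non-chelated Felkin–Anh addition anti to the C3 acyloxy group gives the anti diol monoester with a (2S) carbinol, which is exactly the epimer that inversion turns into (2R). This removes ring B and C2 and leaves a lactol with only C3 and C4 to set.

**16 from 7, 14 and 10 (through 15).** Three bonds are cut at once: C4–C4a, C3–O3 and O1–C2. The precursors are enal 7, achiral phenol 14 and symmetrical peroxide 10. Ring A adds to the iminium ion of 7, the resulting aldehyde is acyloxylated through its enamine, and the phenol closes the lactol. Two adjustments make this defensible. A single amine would bring ring A and the galloyloxy group in from the same side of the extended chain, which after ring closure is the 3,4-cis lactol, so two amines of opposite configuration are used, one for each cycle. Peroxide 10 would oxidise free 14, so 10 and the second amine are added only after 14 has been consumed and its oxygen is tied up in lactol 15.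

**7 from 4 and 5 (through 6).** The bond cut is C4–C8', the future interflavan bond, made here as an aryl–alkenyl bond by Suzuki–Miyaura coupling. Its position is fixed by the C–Br bond of 4, so no 4→6 isomer or oligomer can form. A Heck-type vinylation of 4 was weighed and set aside, because insertion is slow for a di-ortho-oxygenated aryl bromide and the direction of β-hydride elimination is uncertain. Boronate 5 brings the E geometry and the aldehyde oxidation level with it.

**4 from 3, 2 and 1.** The C8'–Br bond and five O–benzyl bonds are cut back to (+)-catechin 1. The 3'-hydroxyl is benzylated as well, because it would otherwise compete in the Mitsunobu step.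

**10 from 8 (through 9).** The two acyl–O bonds of the peroxide are cut, which leads to two molecules of acid 8 for each molecule of 10, joined through acid chloride 9 to the two oxygens of hydrogen peroxide.

**13 from 12 and 11.** Ring B must carry benzyl ethers, since methyl ethers could not be removed from 20. Bromide 11 is therefore demethylated to triol 12 and benzylated to 13.

## Roads not taken

Alternative 1: The cut removes three bonds of ring D (C8'–C8a', C6'–C7', C4a'–C8a'). Ring D would be grown on a C4 alkynyl group by Danheiser benzannulation of ynol silyl ether A1 with cyclobutenone A2, giving A3. Its merit is that the interflavan carbon–carbon bond exists before ring D does, so 4→6 isomers are impossible, and C2 and C3 of the upper unit can be taken from established flavan-3-ol chemistry. In this respect it is safer than the chosen plan, which has to create C2, C3 and C4. Its weak points are that A2 carries the whole ring E and ring F side chain with two stereocentres and needs its own asymmetric synthesis, that the benzannulation needs heat on a substrate with a labile C4 substituent, and that after A3 ring F must still be closed at C2', the silyl groups removed and O3 galloylated. Against the better upper-unit stereocontrol of this road, the chosen plan sets the use of intact 1 for rings D, E and F and a much shorter sequence.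

Alternative 2: The cut is C4–C4a. A Lewis acid would open the C3–C4 trans-epoxide of aryl ether A4, and the ortho carbon of its 3,5-dibenzyloxyphenoxy group would attack C4 to give A5 with a free C3 hydroxyl. The end-game is better than in the chosen plan: the gallate is put on after all skeletal bonds exist, so no organometallic reagent meets an ester and no Mitsunobu closure is needed, and the 3,4-trans relation follows from anti opening. The weak points lie earlier. C4 of A4 is benzylic to the trioxygenated ring D, so opening will have cationic character, with loss of configuration at C4 and competing hydride shift. A4 itself needs an aryl ether at a hindered benzylic stereocentre and a diastereoselective epoxidation next to it, which costs at least as many steps as the route to 16, and the benzylic C2–O1 ether is exposed to the Lewis acid. Against the safer end-game, the chosen plan sets three simple components and catalyst control of C3 and C4.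

Alternative 3: The cut is O1–C2, combined with creation of C4 by group selection. Acid would activate the cis-epoxide of bis-phenol A6, and one of the two diastereotopic phenols on C4 would attack C2 with inversion to give A7. The 2,3-cis relation comes stereospecifically from a cis-epoxide, which is more reliable than the pairing of Felkin–Anh addition and Mitsunobu inversion in the chosen plan, and C4 arises without an external chiral reagent. The weak points are that the aryl group left over in A7 is only a phloroglucinol ring, so ring F, C2', C3' and ring E would all have to be built onto a crowded phenol, which amounts to a second catechin synthesis, and that the selection between the two phenols rests on C3 alone and may be modest. This road is better at C2 but far longer, whereas the chosen plan takes the lower unit ready-made from 1.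

Key step: step 8

## Route

Remark on the chemistry: boronate 5 and both enantiomers of the two prolinol silyl ethers are taken as commercial; lactols 15 and 16 are anomeric mixtures, so C2 is left undefined in their SMILES.

Step 1
Reactants: 1 (+)-catechin
Product: 2 5,7,3',4'-tetra-O-benzylcatechin
Conditions: BnBr, K2CO3, DMF, rt
Reagents that add atoms: benzyl bromide, BrCc1ccccc1
Why: Williamson etherification; carbonate deprotonates only the four phenols, so the secondary hydroxyl stays free and no stereocentre is touched.

Step 2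
Reactants: 2 5,7,3',4'-tetra-O-benzylcatechin
Product: 3 8-bromo-5,7,3',4'-tetra-O-benzylcatechin
Conditions: NBS, CH2Cl2, −78 °C to rt
Reagents that add atoms: N-bromosuccinimide, O=C1CCC(=O)N1Br
Why: Electrophilic aromatic bromination; the phloroglucinol-type ring is far more nucleophilic than the catechol ring, and 5,7-di-O-benzyl flavan-3-ols are brominated at C8 in preference to C6 at low temperature.

Step 3
Reactants: 3 8-bromo-5,7,3',4'-tetra-O-benzylcatechin
Product: 4 8-bromo-3,5,7,3',4'-penta-O-benzylcatechin
Conditions: NaH, BnBr, DMF, 0 °C to rt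
Reagents that add atoms: benzyl bromide, BrCc1ccccc1
Why: Williamson etherification of the sodium alkoxide; the aryl bromide is inert, and the secondary hydroxyl is masked so that it cannot compete in the Mitsunobu step.

Step 4
Reactants: 4 8-bromo-3,5,7,3',4'-penta-O-benzylcatechin; 5 (E)-2-(3,3-diethoxyprop-1-enyl)-4,4,5,5-tetramethyl-1,3,2-dioxaborolane
Product: 7 (E)-3-(3,5,7,3',4'-penta-O-benzylcatechin-8-yl)propenal, via diethyl acetal 6 (not isolated)
Conditions: Pd(OAc)2 (5 mol %), SPhos (10 mol %), K3PO4, toluene/H2O, 90 °C; then 1 M HCl, THF, rt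
Reagents that add atoms: water, O
Why: Suzuki–Miyaura coupling; the biaryl dialkylphosphine lets zerovalent palladium insert into the hindered electron-rich C–Br bond, the alkenyl group transfers with retention of the E geometry, and dilute acid hydrolyses the allylic acetal to the enal.

Step 5
Reactants: 8 3,4,5-tris(benzyloxy)benzoic acid (two molecules for each molecule of 10)
Product: 10 bis[3,4,5-tris(benzyloxy)benzoyl] peroxide, via acid chloride 9 (not isolated)
Conditions: (COCl)2, DMF (cat.), CH2Cl2, rt; evaporate; then 30% aq H2O2 (0.5 equiv per 9), NaOH, THF/H2O, 0 °C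
Reagents that add atoms: hydrogen peroxide, OO; second molecule of 3,4,5-tris(benzyloxy)benzoic acid 8 (enters as its chloride 9), OC(=O)c1cc(OCc9ccccc9)c(OCc9ccccc9)c(OCc9ccccc9)c1
Why: Acid chloride formation followed by Schotten–Baumann acylation of hydroperoxide at both oxygens, the standard preparation of symmetrical diaroyl peroxides; each molecule of 10 takes its two aroyl groups from two molecules of 8 and its O–O unit from hydrogen peroxide. The product should be kept cold and used fresh.

Step 6
Reactants: 11 5-bromo-1,2,3-trimethoxybenzene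
Product: 12 5-bromobenzene-1,2,3-triol
Conditions: BBr3, CH2Cl2, −78 °C to rt; then H2O
Reagents that add atoms: none
Why: Lewis-acid cleavage of aryl methyl ethers by BBr3; the aryl bromide is unaffected.

Step 7
Reactants: 12 5-bromobenzene-1,2,3-triol
Product: 13 5-bromo-1,2,3-tris(benzyloxy)benzene
Conditions: BnBr, K2CO3, DMF, 60 °C, under argon
Reagents that add atoms: benzyl bromide, BrCc1ccccc1
Why: Williamson etherification under inert gas to protect the air-sensitive pyrogallol; ring B now carries ethers that leave in the final hydrogenolysis.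

Step 8
Reactants: 7 (E)-3-(3,5,7,3',4'-penta-O-benzylcatechin-8-yl)propenal; 14 3,5-bis(benzyloxy)phenol; 10 bis[3,4,5-tris(benzyloxy)benzoyl] peroxide
Product: 16 (3R,4R)-5,7-bis(benzyloxy)-3-[3,4,5-tris(benzyloxy)benzoyloxy]-4-(3,5,7,3',4'-penta-O-benzylcatechin-8-yl)chroman-2-ol (anomeric mixture), via 4-arylchroman-2-ol 15 (not isolated)
Conditions: (S)-2-[bis(3,5-bis(trifluoromethyl)phenyl)(trimethylsilyloxy)methyl]pyrrolidine (10 mol %), PhCO2H (10 mol %), toluene, 0 °C to rt; then (R)-2-[diphenyl(trimethylsilyloxy)methyl]pyrrolidine (30 mol %), 10 (1.3 equiv), hydroquinone (10 mol %), THF, 0 °C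
Reagents that add atoms: none
Why: Proposed new method: the electron-poor (S)-amine condenses with enal 7 to an E-iminium ion with one face shielded by the diarylsilyloxymethyl group, the ortho carbon of phenol 14 adds to C4 from the open face (Friedel–Crafts conjugate addition, C4–C4a, C4 set as R by the first amine), and hydrolysis followed by 6-exo-trig hemiacetalisation of the ring A hydroxyl onto the aldehyde carbon gives lactol 15 (O1–C2, ring C). When peroxide 10 and the (R)-amine are then added, the open aldehyde in equilibrium with 15 forms an E-enamine that attacks the O–O bond of 10 through the face left open by the second amine (C3–O3, C3 set as R by the second amine), and the released α-acyloxy aldehyde closes again by the same 6-exo-trig hemiacetalisation to 16, the anomeric centre C2 staying uncontrolled because step 9 removes it. The closest known reaction types are the amine-catalysed Friedel–Crafts addition and lactolisation of electron-rich phenols with enals, the enamine α-benzoyloxylation of aldehydes with dibenzoyl peroxide, and iminium–enamine cascades run with two amines of chosen configuration; their union with a phenol, a diaroyl peroxide and a hindered β-aryl enal is new. Two amines of opposite configuration are required because one amine alone would deliver ring A and the galloyloxy group from the same side of the extended chain, which is the 3,4-cis lactol; the second amine is the more nucleophilic and is present in threefold amount, so it should dominate the enamine cycle. Regioselectivity for the ortho carbon of 14 is needed and is secured by hydrogen bonding of the phenol hydroxyl in the ion pair, by the greater crowding of the carbon between the two benzyloxy groups, and by the lactol trap that only the ortho adduct can reach. Chemoselectivity between the oxidisable phenol and the peroxide is secured by the order of addition, since 14 is consumed and its oxygen bound in 15 before 10 is admitted, and the interflavan position is already fixed at C8' by the C–Br bond of 4.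

Step 9
Reactants: 16 (3R,4R)-5,7-bis(benzyloxy)-3-[3,4,5-tris(benzyloxy)benzoyloxy]-4-(3,5,7,3',4'-penta-O-benzylcatechin-8-yl)chroman-2-ol; 13 5-bromo-1,2,3-tris(benzyloxy)benzene
Product: 18 (1S,2R,3R)-1-[3,4,5-tris(benzyloxy)phenyl]-3-[2-hydroxy-4,6-bis(benzyloxy)phenyl]-3-(3,5,7,3',4'-penta-O-benzylcatechin-8-yl)propane-1,2-diol 2-[3,4,5-tris(benzyloxy)benzoate], via arylmagnesium bromide 17 (not isolated)
Conditions: 13, Mg, THF, 50 °C; then add to 16 (3 equiv of 17), THF, −78 °C; AcOH at −78 °C
Reagents that add atoms: none
Why: Grignard addition to a lactol: the first equivalent deprotonates the phenolic hemiacetal, which collapses to the phenoxide aldehyde, and the next adds to the aldehyde anti to the C3 acyloxy group (polar Felkin–Anh, the ester oxygen being too poor a donor for chelation in THF), which sets C2 (carbon 1 of the propane chain) as S. The electron-rich, hindered gallate should resist both attack and migration at −78 °C, and the cold acid quench removes the alkoxide before warming.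

Step 10
Reactants: 18 (1S,2R,3R)-1-[3,4,5-tris(benzyloxy)phenyl]-3-[2-hydroxy-4,6-bis(benzyloxy)phenyl]-3-(3,5,7,3',4'-penta-O-benzylcatechin-8-yl)propane-1,2-diol 2-[3,4,5-tris(benzyloxy)benzoate]
Product: 19 trideca-O-benzyl-3-O-galloylepigallocatechin-(4β→8)-catechin
Conditions: PPh3, DIAD, THF, 0 °C to rt
Reagents that add atoms: none
Why: Intramolecular Mitsunobu etherification; the ring A phenol is the acidic partner and displaces the benzylic alkoxyphosphonium group in a 6-exo-tet SN2 closure, which inverts C2 from S to R and gives the 2,3-cis, 3,4-trans flavan.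

Step 11
Reactants: 19 trideca-O-benzyl-3-O-galloylepigallocatechin-(4β→8)-catechin
Product: 20 3-O-galloylepigallocatechin-(4β→8)-catechin (CNP0129434.1)
Conditions: H2 (1 atm), Pd(OH)2 on carbon, THF/MeOH/H2O, rt
Reagents that add atoms: none
Why: Hydrogenolysis of all thirteen benzyl ethers under neutral conditions; the gallate ester, the ring C–O bonds at C2 and C2' and the acid-labile C4–C8' bond should survive, as they do in the deprotection of benzylated flavan oligomers.

## Compound list

1 | (+)-catechin, (2R,3S) | O[C@H]1Cc2c(O)cc(O)cc2O[C@@H]1c1ccc(O)c(O)c1 | starting material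
2 | (2R,3S)-5,7,3',4'-tetra-O-benzylcatechin | O[C@H]1Cc2c(OCc9ccccc9)cc(OCc9ccccc9)cc2O[C@@H]1c1ccc(OCc9ccccc9)c(OCc9ccccc9)c1 | intermediate
3 | (2R,3S)-8-bromo-5,7,3',4'-tetra-O-benzylcatechin | O[C@H]1Cc2c(OCc9ccccc9)cc(OCc9ccccc9)c(Br)c2O[C@@H]1c1ccc(OCc9ccccc9)c(OCc9ccccc9)c1 | intermediate
4 | (2R,3S)-8-bromo-3,5,7,3',4'-penta-O-benzylcatechin | O(Cc9ccccc9)[C@H]1Cc2c(OCc9ccccc9)cc(OCc9ccccc9)c(Br)c2O[C@@H]1c1ccc(OCc9ccccc9)c(OCc9ccccc9)c1 | intermediate
5 | (E)-2-(3,3-diethoxyprop-1-enyl)-4,4,5,5-tetramethyl-1,3,2-dioxaborolane | CCOC(OCC)/C=C/B1OC(C)(C)C(C)(C)O1 | starting material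
6 | (E)-8-(3,3-diethoxyprop-1-enyl)-3,5,7,3',4'-penta-O-benzylcatechin (not isolated) | CCOC(OCC)/C=C/c1c(OCc9ccccc9)cc(OCc9ccccc9)c2c1O[C@H](c1ccc(OCc9ccccc9)c(OCc9ccccc9)c1)[C@@H](OCc9ccccc9)C2 | intermediate
7 | (E)-3-(3,5,7,3',4'-penta-O-benzylcatechin-8-yl)propenal | O=C/C=C/c1c(OCc9ccccc9)cc(OCc9ccccc9)c2c1O[C@H](c1ccc(OCc9ccccc9)c(OCc9ccccc9)c1)[C@@H](OCc9ccccc9)C2 | intermediate
8 | 3,4,5-tris(benzyloxy)benzoic acid | OC(=O)c1cc(OCc9ccccc9)c(OCc9ccccc9)c(OCc9ccccc9)c1 | starting material
9 | 3,4,5-tris(benzyloxy)benzoyl chloride (not isolated) | ClC(=O)c1cc(OCc9ccccc9)c(OCc9ccccc9)c(OCc9ccccc9)c1 | intermediate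
10 | bis[3,4,5-tris(benzyloxy)benzoyl] peroxide | O=C(OOC(=O)c1cc(OCc9ccccc9)c(OCc9ccccc9)c(OCc9ccccc9)c1)c1cc(OCc9ccccc9)c(OCc9ccccc9)c(OCc9ccccc9)c1 | intermediate
11 | 5-bromo-1,2,3-trimethoxybenzene | COc1cc(Br)cc(OC)c1OC | starting material
12 | 5-bromobenzene-1,2,3-triol | Oc1cc(Br)cc(O)c1O | intermediate
13 | 5-bromo-1,2,3-tris(benzyloxy)benzene | Brc1cc(OCc9ccccc9)c(OCc9ccccc9)c(OCc9ccccc9)c1 | intermediate
14 | 3,5-bis(benzyloxy)phenol | Oc1cc(OCc9ccccc9)cc(OCc9ccccc9)c1 | starting material
15 | (4R)-5,7-bis(benzyloxy)-4-(3,5,7,3',4'-penta-O-benzylcatechin-8-yl)chroman-2-ol, anomeric mixture (not isolated) | O1C(O)C[C@@H](c3c(OCc9ccccc9)cc(OCc9ccccc9)c4c3O[C@H](c3ccc(OCc9ccccc9)c(OCc9ccccc9)c3)[C@@H](OCc9ccccc9)C4)c2c(OCc9ccccc9)cc(OCc9ccccc9)cc21 | intermediate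
16 | (3R,4R)-5,7-bis(benzyloxy)-3-[3,4,5-tris(benzyloxy)benzoyloxy]-4-(3,5,7,3',4'-penta-O-benzylcatechin-8-yl)chroman-2-ol, anomeric mixture | O1C(O)[C@H](OC(=O)c3cc(OCc9ccccc9)c(OCc9ccccc9)c(OCc9ccccc9)c3)[C@@H](c3c(OCc9ccccc9)cc(OCc9ccccc9)c4c3O[C@H](c3ccc(OCc9ccccc9)c(OCc9ccccc9)c3)[C@@H](OCc9ccccc9)C4)c2c(OCc9ccccc9)cc(OCc9ccccc9)cc21 | intermediate
17 | [3,4,5-tris(benzyloxy)phenyl]magnesium bromide (not isolated) | Br[Mg]c1cc(OCc9ccccc9)c(OCc9ccccc9)c(OCc9ccccc9)c1 | intermediate
18 | (1S,2R,3R)-1-[3,4,5-tris(benzyloxy)phenyl]-3-[2-hydroxy-4,6-bis(benzyloxy)phenyl]-3-(3,5,7,3',4'-penta-O-benzylcatechin-8-yl)propane-1,2-diol 2-[3,4,5-tris(benzyloxy)benzoate]; propane carbons 1, 2, 3 are flavan C2, C3, C4 | O[C@@H](c1cc(OCc9ccccc9)c(OCc9ccccc9)c(OCc9ccccc9)c1)[C@H](OC(=O)c1cc(OCc9ccccc9)c(OCc9ccccc9)c(OCc9ccccc9)c1)[C@@H](c1c(OCc9ccccc9)cc(OCc9ccccc9)c2c1O[C@H](c1ccc(OCc9ccccc9)c(OCc9ccccc9)c1)[C@@H](OCc9ccccc9)C2)c1c(O)cc(OCc9ccccc9)cc1OCc9ccccc9 | intermediate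
19 | trideca-O-benzyl-3-O-galloylepigallocatechin-(4β→8)-catechin; upper unit 2R,3R,4R, lower unit 2R,3S, every hydroxyl of 20 as its benzyl ether | O=C(O[C@@H]1[C@@H](c2c(OCc9ccccc9)cc(OCc9ccccc9)c3c2O[C@H](c2ccc(OCc9ccccc9)c(OCc9ccccc9)c2)[C@@H](OCc9ccccc9)C3)c2c(OCc9ccccc9)cc(OCc9ccccc9)cc2O[C@@H]1c1cc(OCc9ccccc9)c(OCc9ccccc9)c(OCc9ccccc9)c1)c1cc(OCc9ccccc9)c(OCc9ccccc9)c(OCc9ccccc9)c1 | intermediate
20 | 3-O-galloylepigallocatechin-(4β→8)-catechin (CNP0129434.1); upper unit 2R,3R,4R, lower unit 2R,3S | O=C(O[C@@H]1[C@@H](c2c(O)cc(O)c3c2O[C@H](c2ccc(O)c(O)c2)[C@@H](O)C3)c2c(O)cc(O)cc2O[C@@H]1c1cc(O)c(O)c(O)c1)c1cc(O)c(O)c(O)c1 | target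

## Step count and risks

Total step count: 11. Longest linear sequence: 8 steps (steps 1, 2, 3, 4, 8, 9, 10, 11, from 1 to 20).

**Step 8 (key step, the one new method).** Three things are most likely to go wrong. Conjugate addition may be slow, because the iminium ion of 7 is stabilised by the trioxygenated ring D and flanked by two ortho oxygens. The first amine may leak into the enamine cycle, which would erode the 3,4-trans selectivity. The amines may be N-acyloxylated by 10, which would stall turnover.

The fallback uses known chemistry and sets out from 7 and 14. The first stage alone, a known amine-catalysed phenol–enal Friedel–Crafts lactolisation, is run with the (S)-amine and 15 is isolated. Oxidation of 15 (TEMPO, PhI(OAc)2) gives (4R)-5,7-bis(benzyloxy)-4-(3,5,7,3',4'-penta-O-benzylcatechin-8-yl)chroman-2-one F1. Its lithium enolate (LiN(SiMe3)2, THF, −78 °C) is hydroxylated with 2-(phenylsulfonyl)-3-phenyloxaziridine anti to the C4 aryl group, giving (3R,4R)-3-hydroxy-5,7-bis(benzyloxy)-4-(3,5,7,3',4'-penta-O-benzylcatechin-8-yl)chroman-2-one F2. Steglich esterification of F2 with acid 8 (DCC, DMAP) gives (3R,4R)-3-[3,4,5-tris(benzyloxy)benzoyloxy]-5,7-bis(benzyloxy)-4-(3,5,7,3',4'-penta-O-benzylcatechin-8-yl)chroman-2-one F3. Reduction with i-Bu2AlH at −78 °C takes the more electrophilic aryl lactone to the lactol and comes back to the route at 16.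

**Step 9.** The likely failures are transfer of the galloyl group from O3 to the new C2 magnesium alkoxide, enolisation of the α-acyloxy aldehyde by the basic reagent, and loss of Felkin–Anh selectivity, because the bulky C4 substituent competes with the acyloxy group for the position anti to the nucleophile. The fallback sets out from 16 and 13. Bromide 13 is converted (n-BuLi, then B(OiPr)3, then aqueous acid) into [3,4,5-tris(benzyloxy)phenyl]boronic acid F4. F4 is added to the aldehyde form of 16 with [Rh(OH)(cod)]2 as catalyst in dioxane/H2O. The rhodium alkoxide is protonated at once, so no basic alkoxide persists next to the ester, and the same non-chelated facial preference is expected. The fallback comes back at 18.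

**Step 10.** The likely failure is loss of clean inversion, through ionisation of the benzylic alkoxyphosphonium ion (the para benzyloxy group stabilises the cation), through participation of the neighbouring gallate carbonyl, or through elimination towards C3. The fallback sets out from 18. Oxidation of the benzylic alcohol (MnO2, CH2Cl2) gives the open-chain aryl ketone (2R,3R)-3-[2-hydroxy-4,6-bis(benzyloxy)phenyl]-1-oxo-1-[3,4,5-tris(benzyloxy)phenyl]-3-(3,5,7,3',4'-penta-O-benzylcatechin-8-yl)propan-2-yl 3,4,5-tris(benzyloxy)benzoate F5, whose ring A phenol adds to the ketone to give the cyclic hemiketal (3R,4R)-2-[3,4,5-tris(benzyloxy)phenyl]-3-[3,4,5-tris(benzyloxy)benzoyloxy]-5,7-bis(benzyloxy)-4-(3,5,7,3',4'-penta-O-benzylcatechin-8-yl)chroman-2-ol F6. Ionic hydrogenation of F6 (Et3SiH, BF3·OEt2, CH2Cl2/MeCN, −40 °C) should deliver hydride to the C2 oxocarbenium ion trans to the participating 3-acyloxy group, which is the 2,3-cis flavan. The fallback comes back at 19.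

**Step 4.** The likely failures are slow oxidative addition into the di-ortho-oxygenated C8–Br bond and protodeboronation of 5 during the long heating. The fallback sets out from 4 and reverses the polarity. Bromine–lithium exchange (n-BuLi, THF, −78 °C) gives 8-lithio-3,5,7,3',4'-penta-O-benzylcatechin F7. F7 is added to 3-(dimethylamino)acrolein, and dilute acid work-up eliminates dimethylamine to give the E-enal. The fallback comes back at 7.

## Further compounds

F1 | step 8 | (4R)-5,7-bis(benzyloxy)-4-(3,5,7,3',4'-penta-O-benzylcatechin-8-yl)chroman-2-one | O1C(=O)C[C@@H](c3c(OCc9ccccc9)cc(OCc9ccccc9)c4c3O[C@H](c3ccc(OCc9ccccc9)c(OCc9ccccc9)c3)[C@@H](OCc9ccccc9)C4)c2c(OCc9ccccc9)cc(OCc9ccccc9)cc21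
F2 | step 8 | (3R,4R)-3-hydroxy-5,7-bis(benzyloxy)-4-(3,5,7,3',4'-penta-O-benzylcatechin-8-yl)chroman-2-one | O1C(=O)[C@H](O)[C@@H](c3c(OCc9ccccc9)cc(OCc9ccccc9)c4c3O[C@H](c3ccc(OCc9ccccc9)c(OCc9ccccc9)c3)[C@@H](OCc9ccccc9)C4)c2c(OCc9ccccc9)cc(OCc9ccccc9)cc21
F3 | step 8 | (3R,4R)-3-[3,4,5-tris(benzyloxy)benzoyloxy]-5,7-bis(benzyloxy)-4-(3,5,7,3',4'-penta-O-benzylcatechin-8-yl)chroman-2-one | O1C(=O)[C@H](OC(=O)c3cc(OCc9ccccc9)c(OCc9ccccc9)c(OCc9ccccc9)c3)[C@@H](c3c(OCc9ccccc9)cc(OCc9ccccc9)c4c3O[C@H](c3ccc(OCc9ccccc9)c(OCc9ccccc9)c3)[C@@H](OCc9ccccc9)C4)c2c(OCc9ccccc9)cc(OCc9ccccc9)cc21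
F4 | step 9 | [3,4,5-tris(benzyloxy)phenyl]boronic acid | OB(O)c1cc(OCc9ccccc9)c(OCc9ccccc9)c(OCc9ccccc9)c1
F5 | step 10 | (2R,3R)-3-[2-hydroxy-4,6-bis(benzyloxy)phenyl]-1-oxo-1-[3,4,5-tris(benzyloxy)phenyl]-3-(3,5,7,3',4'-penta-O-benzylcatechin-8-yl)propan-2-yl 3,4,5-tris(benzyloxy)benzoate | O=C(c1cc(OCc9ccccc9)c(OCc9ccccc9)c(OCc9ccccc9)c1)[C@H](OC(=O)c1cc(OCc9ccccc9)c(OCc9ccccc9)c(OCc9ccccc9)c1)[C@@H](c1c(OCc9ccccc9)cc(OCc9ccccc9)c2c1O[C@H](c1ccc(OCc9ccccc9)c(OCc9ccccc9)c1)[C@@H](OCc9ccccc9)C2)c1c(O)cc(OCc9ccccc9)cc1OCc9ccccc9
F6 | step 10 | (3R,4R)-2-[3,4,5-tris(benzyloxy)phenyl]-3-[3,4,5-tris(benzyloxy)benzoyloxy]-5,7-bis(benzyloxy)-4-(3,5,7,3',4'-penta-O-benzylcatechin-8-yl)chroman-2-ol, anomeric mixture | O1C(O)(c3cc(OCc9ccccc9)c(OCc9ccccc9)c(OCc9ccccc9)c3)[C@H](OC(=O)c3cc(OCc9ccccc9)c(OCc9ccccc9)c(OCc9ccccc9)c3)[C@@H](c3c(OCc9ccccc9)cc(OCc9ccccc9)c4c3O[C@H](c3ccc(OCc9ccccc9)c(OCc9ccccc9)c3)[C@@H](OCc9ccccc9)C4)c2c(OCc9ccccc9)cc(OCc9ccccc9)cc21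
F7 | step 4 | 8-lithio-3,5,7,3',4'-penta-O-benzylcatechin | [Li]c1c(OCc9ccccc9)cc(OCc9ccccc9)c2c1O[C@H](c1ccc(OCc9ccccc9)c(OCc9ccccc9)c1)[C@@H](OCc9ccccc9)C2
A1 | alternative 1 | (2R,3R,4β)-5,7-bis(benzyloxy)-2-[3,4,5-tris(benzyloxy)phenyl]-3-(tert-butyldimethylsilyloxy)-4-[(triisopropylsilyloxy)ethynyl]chroman | O1[C@H](c3cc(OCc9ccccc9)c(OCc9ccccc9)c(OCc9ccccc9)c3)[C@H](O[Si](C)(C)C(C)(C)C)[C@@H](C#CO[Si](C(C)C)(C(C)C)C(C)C)c2c(OCc9ccccc9)cc(OCc9ccccc9)cc21
A2 | alternative 1 | 3-benzyloxy-4-{[5-(3,4-bis(benzyloxy)phenyl)-2,2-dimethyl-1,3-dioxolan-4-yl]methyl}cyclobut-2-enone | O=C1C=C(OCc9ccccc9)C1C[C@@H]2OC(C)(C)O[C@H]2c3ccc(OCc9ccccc9)c(OCc9ccccc9)c3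
A3 | alternative 1 | protected epigallocatechin bearing at C4 (β) the new ring D, a 2-hydroxy-6-(triisopropylsilyloxy)-4-benzyloxy-3-(acetonide-protected 2,3-dihydroxy-3-arylpropyl)phenyl group | O1[C@H](c3cc(OCc4ccccc4)c(OCc4ccccc4)c(OCc4ccccc4)c3)[C@H](O[Si](C)(C)C(C)(C)C)[C@@H](c5c(O[Si](C(C)C)(C(C)C)C(C)C)cc(OCc4ccccc4)c(C[C@@H]6OC(C)(C)O[C@H]6c7ccc(OCc4ccccc4)c(OCc4ccccc4)c7)c5O)c2c(OCc4ccccc4)cc(OCc4ccccc4)cc21
A4 | alternative 2 | open-chain 3,5-bis(benzyloxy)phenyl ether at C2 carrying ring B, with a C3–C4 trans-epoxide whose C4 bears the penta-O-benzylcatechin-8-yl group | O(c1cc(OCc9ccccc9)cc(OCc9ccccc9)c1)[C@H](c1cc(OCc9ccccc9)c(OCc9ccccc9)c(OCc9ccccc9)c1)[C@@H]1O[C@H]1c1c(OCc9ccccc9)cc(OCc9ccccc9)c2c1O[C@H](c1ccc(OCc9ccccc9)c(OCc9ccccc9)c1)[C@@H](OCc9ccccc9)C2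
A5 | alternative 2 | deca-O-benzyl epigallocatechin-(4β→8)-catechin with free C3 hydroxyl | O1[C@H](c3cc(OCc4ccccc4)c(OCc4ccccc4)c(OCc4ccccc4)c3)[C@H](O)[C@@H](c5c(OCc4ccccc4)cc(OCc4ccccc4)c6c5O[C@H](c7ccc(OCc4ccccc4)c(OCc4ccccc4)c7)[C@@H](OCc4ccccc4)C6)c2c(OCc4ccccc4)cc(OCc4ccccc4)cc21
A6 | alternative 3 | cis-2-[3,4,5-tris(benzyloxy)phenyl]-3-{bis[2-hydroxy-4,6-bis(benzyloxy)phenyl]methyl}oxirane | c1(cc(OCc9ccccc9)c(OCc9ccccc9)c(OCc9ccccc9)c1)[C@@H]1O[C@@H]1C(c1c(O)cc(OCc9ccccc9)cc1OCc9ccccc9)c1c(O)cc(OCc9ccccc9)cc1OCc9ccccc9
A7 | alternative 3 | penta-O-benzylepigallocatechin bearing at C4 (β) a 2-hydroxy-4,6-bis(benzyloxy)phenyl group, C3 hydroxyl free | O1[C@H](c3cc(OCc4ccccc4)c(OCc4ccccc4)c(OCc4ccccc4)c3)[C@H](O)[C@@H](c5c(O)cc(OCc4ccccc4)cc5OCc4ccccc4)c2c(OCc4ccccc4)cc(OCc4ccccc4)cc21
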